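The data come from a simulation with constants of no real substance, noise included.

The ratio I follow is the gap between the two substrates per unit of precatalyst charged. A single-handed catalyst acts on a racemate here, and partner is consumed, so the question is where that gap sits: in product, or on the catalyst.

| setting | violet | grey | blue | flask |
|---|---|---|---|---|
| left-handed substrate | 0.050 M | 0.075 M | 0.10 M | 0.10 M |
| right-handed substrate | 0.050 M | 0.075 M | 0.10 M | 0.10 M |
| partner | 0.080 M | 0.080 M | 0.080 M | 0.0800 M |
| precatalyst | 15 mM | 15 mM | 22 mM | 15 mM |
| remark | run made earlier | run made earlier | run made earlier |  |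
| time |  |  |  | 12 h |

| run | time / h | left-handed substrate / % | right-handed substrate / % |
|---|---|---|---|
| violet | 1.33 | 47.9 | 46.3 |
| violet | 2.50 | 44.7 | 44.2 |
| violet | 4.00 | 41.5 | 40.1 |
| violet | 5.00 | 40.0 | 39.0 |
| violet | 6.00 | 39.7 | 38.6 |
| violet | 8.00 | 37.7 | 36.6 |
| grey | 1.33 | 46.9 | 47.4 |
| grey | 2.50 | 46.1 | 44.9 |
| grey | 4.00 | 43.5 | 41.9 |
| grey | 5.00 | 42.1 | 40.4 |
| grey | 6.00 | 41.7 | 40.0 |
| grey | 8.00 | 41.0 | 39.4 |
| blue | 0.500 | 49.9 | 48.9 |
| blue | 1.00 | 48.3 | 48.6 |
| blue | 2.00 | 44.6 | 44.5 |
| blue | 4.00 | 42.7 | 40.5 |
| blue | 8.00 | 41.8 | 40.0 |

(each reading ± 0.5 percentage points)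

- free catalyst is single-handed; left-handed substrate and right-handed substrate are mirror images of each other, charged as a racemate, each of them at the stated concentration
- the analysis behind the earlier runs scatters by 0.5 percentage points, standard deviation
- candidate steps: free catalyst -> spent catalyst; precatalyst -> free catalyst; 2 partner -> self-condensation product; free catalyst + left-handed substrate <-> catalyst intermediate A; partner + catalyst intermediate B -> free catalyst + right-handed product; free catalyst + right-handed substrate <-> catalyst intermediate B; partner + catalyst intermediate A -> free catalyst + left-handed product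
- an excess is the difference of the two amounts in percent of their sum
- an excess is below zero if the other one leads

1. part of the left-handed substrate and right-handed substrate charged together that has reacted at 12 h
2. excess of left-handed product over right-handed product in the product at 12 h
3. excess of right-handed substrate over left-handed substrate among what is left of the two at 12 h

In blue, the gap (left-handed substrate minus right-handed substrate) starts at zero with the racemic charge. It stands at 0.1 percentage points at 2.00 h, inside the scatter of 0.5 points per reading, while substrate falls by an average 10.9 mM/h. The readings put the knee before 4.00 h, and the level reads 2.2 points, then 1.8 points. Pooling those two readings, the gap ratio is 0.182: level gap in mM per mM of precatalyst charged.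

| run | precatalyst | level gap | substrate lost, last reading |
|---|---|---|---|
| violet | 15 mM | 1.10 mM | 25.7 mM |
| grey | 15 mM | 2.48 mM | 29.4 mM |
| blue | 22 mM | 4.00 mM | 36.4 mM |

From violet to grey, at equal precatalyst, the gap grows by a factor 2.25 and the loss by 1.14. A gap pooled from two readings keeps a scatter of about 0.5 points of the charge, so that factor is a rough reading; on it I take the gap to be substrate held on the catalyst rather than product. Blue and the flask share their substrate and partner charges, so I scale by precatalyst, and for the flask the ratio, itself a reading, gives a gap of 2.73 mM.

The forecast says c 16%, eP −8%, eS −1.5%, reasoning: “Right-handed substrate is always slightly lower, so right-handed product leads.” Taking its c, my gap gives eS −1.62%. I part from it on eP, which I expect near zero.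

The flask gives c 16.6%, eP −0.522%, eS −1.75%, so the forecast's eP lies 7.5 points below the flask's.

    free catalyst → spent catalyst (k = 0.0202 /h)
    precatalyst → free catalyst (k = 0.209 /h)
    2 partner → self-condensation product (k = 6.10 /M/h)
    free catalyst + left-handed substrate ⇌ catalyst intermediate A (K = 4.30 /M, k = 393 /M/h)
    partner + catalyst intermediate B → free catalyst + right-handed product (k = 70.0 /M/h)
    free catalyst + right-handed substrate ⇌ catalyst intermediate B (K = 10.3 /M, k = 668 /M/h)
    partner + catalyst intermediate A → free catalyst + left-handed product (k = 165 /M/h)

In the flask at 12.0 h, catalyst intermediate B exceeds catalyst intermediate A by 2.77 mM, against the 2.73 mM from the gap ratio. The product stays near racemic mainly because catalyst intermediate B runs back to free catalyst and right-handed substrate: with that backward run struck out, eP goes from −0.522% to −93.6%. For a neighbour flask, charged like the flask but with 6.00 mM of precatalyst, the ratio gives a gap of 1.09 mM and, with its c of 10.3%, eS −0.608%; that neighbour flask stands at −0.742%.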